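## Retrosynthetic overview

- **Feature the strategy rests on:** in the eight-membered ring, the run C(OAc)-CH(side chain)-C(CH2O)=C(C=O) is, at the ketone level, the 1,3-acyl-shift isomer of a cyclohexanone. The alpha-carbon of that cyclohexanone is the spiro atom of an alpha-acyl-beta-alkylidene-gamma-butyrolactone. The carbinol carbon, CH2, CHMe, the two cyclopropane CH and the butenolide alpha-carbon already trace that six-membered ring.
- **Late disconnections:** target <= Schenck ene reaction at the prenyl alkene <= acetate <= cyclooctanone-fused butenolide <= photochemical six-to-eight ring expansion of the spiro lactone <= Conia-ene closure of a propargylic beta-keto ester.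
- **Fragments:** the ester divides into a norcarane beta-keto ester and a propargylic alcohol. The first comes from propanal and methyl vinyl ketone via (R)-4-methylcyclohexenone, cyclopropanation, and carbonylative 1,2-transposition of the oxygen function. The second comes from (R)-citronellal and formaldehyde.
- **Ring order:** cyclohexenone, cyclopropane, spiro gamma-lactone, then the eight-membered ring by enlargement of the six-membered ring.

Key step: step 12

Remark: the carbinol and ester-bearing carbons created during the carbonyl transposition are carried as mixtures, because both are planarised (ketone, enolate) before the spiro centre is fixed; their SMILES are left open at these atoms.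

## Route

Step 1
Reactants: 1 propanal; 2 methyl vinyl ketone
Product: 3 (R)-2-methyl-5-oxohexanal
Conditions: (S)-2-[methoxy(diphenyl)methyl]pyrrolidine (5 mol %), ethyl 3,4-dihydroxybenzoate (20 mol %), neat, 4 °C
Reagents that add atoms: none
Why: Enamine-catalysed asymmetric Michael addition, in which the E-enamine of propanal is shielded on one face by the methoxy(diphenyl)methyl group, so the enone (activated by hydrogen bonding to the catechol co-catalyst) is taken up on the open face and the methyl-bearing centre is set as R.

Step 2
Reactants: 3 (R)-2-methyl-5-oxohexanal
Product: 5 (R)-4-methylcyclohex-2-en-1-one, via aldol adduct 4 (not isolated)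
Conditions: LiOH (0.1 equiv), i-PrOH, rt
Reagents that add atoms: none
Why: Intramolecular aldol condensation (6-enolendo-exo-trig attack of the methyl ketone enolate on the aldehyde, then E1cB loss of water) under mild base, so that ring closure outruns epimerisation of the alpha-methyl aldehyde and the R centre is carried over unchanged.

Step 3
Reactants: 5 (R)-4-methylcyclohex-2-en-1-one
Product: 6 (1S,5R,6S)-5-methylbicyclo[4.1.0]heptan-2-one
Conditions: Me3S(O)I, NaH, DMSO, rt; chromatographic removal of the minor diastereomer
Reagents that add atoms: trimethylsulfoxonium iodide, C[S+](C)(C)=O.[I-]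
Why: Corey-Chaykovsky cyclopropanation, in which the soft sulfoxonium ylide adds 1,4 on the enone face opposite the adjacent methyl group and the enolate then displaces DMSO (3-exo-tet), giving the necessarily cis-fused cyclopropane with its CH2 trans to the methyl.

Step 4
Reactants: 6 (1S,5R,6S)-5-methylbicyclo[4.1.0]heptan-2-one
Product: 8 (1S,5R,6S)-5-methylbicyclo[4.1.0]hept-2-en-2-yl trifluoromethanesulfonate, via lithium enolate 7 (not isolated)
Conditions: LDA, THF, -78 °C; then PhNTf2, -78 °C to 0 °C
Reagents that add atoms: N-phenylbis(trifluoromethanesulfonimide), FC(F)(F)S(=O)(=O)N(c1ccccc1)S(=O)(=O)C(F)(F)F; LDA (lithium of 7 only), [Li]N(C(C)C)C(C)C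
Why: Kinetic enolate formation and O-sulfonylation, regiochemically unambiguous because deprotonation at the cyclopropane CH would place a double bond exocyclic to the three-membered ring, so only the CH2 flank enolises and no stereocentre is touched.

Step 5
Reactants: 8 (1S,5R,6S)-5-methylbicyclo[4.1.0]hept-2-en-2-yl trifluoromethanesulfonate
Product: 9 methyl (1S,5R,6S)-5-methylbicyclo[4.1.0]hept-2-ene-2-carboxylate
Conditions: Pd(OAc)2 (5 mol %), PPh3 (10 mol %), CO (1 atm), MeOH, Et3N, DMF, rt to 50 °C
Reagents that add atoms: carbon monoxide, [C-]#[O+]; methanol, CO
Why: Palladium-catalysed alkoxycarbonylation of an alkenyl triflate (oxidative addition to zerovalent palladium, CO insertion, methanolysis of the acyl complex) gives the conjugated ester with the ring stereocentres untouched.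

Step 6
Reactants: 9 methyl (1S,5R,6S)-5-methylbicyclo[4.1.0]hept-2-ene-2-carboxylate
Product: 11 methyl (1S,5R,6S)-3-hydroxy-5-methylbicyclo[4.1.0]heptane-2-carboxylate, via pinacol boronate 10 (not isolated)
Conditions: CuCl (5 mol %), DPEphos (5 mol %), NaOt-Bu (10 mol %), B2pin2, MeOH (2 equiv), THF, rt; then NaBO3·4H2O, THF/H2O, rt
Reagents that add atoms: bis(pinacolato)diboron (boryl group of 10), CC1(C)OB(OC1(C)C)B1OC(C)(C)C(C)(C)O1; sodium perborate (hydroxyl oxygen), [Na+].[O-]OB=O
Why: Copper-catalysed conjugate borylation of an alpha,beta-unsaturated ester followed by stereoretentive C-B oxidation puts oxygen on the beta-carbon and so completes the 1,2-shift of the oxygen function, the two new centres needing no control because both are planarised in later steps.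

Step 7
Reactants: 11 methyl (1S,5R,6S)-3-hydroxy-5-methylbicyclo[4.1.0]heptane-2-carboxylate
Product: 12 methyl (1S,5R,6S)-5-methyl-3-oxobicyclo[4.1.0]heptane-2-carboxylate
Conditions: Dess-Martin periodinane (1.1 equiv), CH2Cl2, 0 °C to rt
Reagents that add atoms: none
Why: Dess-Martin oxidation of the secondary alcohol under near-neutral conditions gives the beta-keto ester without retro-aldol cleavage or beta-elimination, the ester-bearing carbon remaining a freely equilibrating centre.

Step 8
Reactants: 13 (R)-citronellal
Product: 14 (3R)-3,7-dimethylocta-1,6-dien-1-yl nonafluorobutane-1-sulfonate (E/Z mixture)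
Conditions: n-C4F9SO2F, DBU, DMF, 0 °C to rt
Reagents that add atoms: nonafluorobutane-1-sulfonyl fluoride, FS(=O)(=O)C(F)(F)C(F)(F)C(F)(F)C(F)(F)F
Why: Base-mediated O-sulfonylation of the aldehyde enolate (alkenyl nonaflate formation), preferred to triflic anhydride because an electrophilically activated citronellal would close by a Prins or ene pathway onto its own trisubstituted alkene, and the beta-stereocentre takes no part.

Step 9
Reactants: 14 (3R)-3,7-dimethylocta-1,6-dien-1-yl nonafluorobutane-1-sulfonate; 15 formaldehyde (as paraformaldehyde)
Product: 17 (4R)-4,8-dimethylnon-7-en-2-yn-1-ol, via lithium acetylide 16 (not isolated)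
Conditions: LDA (2.5 equiv), THF, -78 °C; then (CH2O)n, -78 °C to rt
Reagents that add atoms: LDA (lithium of 16 only), [Li]N(C(C)C)C(C)C
Why: Base-induced elimination of the alkenyl sulfonate to the alkyne, whose immediate deprotonation to the acetylide guards the propargylic stereocentre against allene isomerisation, followed by 1,2-addition of the acetylide to formaldehyde.

Step 10
Reactants: 12 methyl (1S,5R,6S)-5-methyl-3-oxobicyclo[4.1.0]heptane-2-carboxylate; 17 (4R)-4,8-dimethylnon-7-en-2-yn-1-ol
Product: 18 (4R)-4,8-dimethylnon-7-en-2-yn-1-yl (1S,5R,6S)-5-methyl-3-oxobicyclo[4.1.0]heptane-2-carboxylate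
Conditions: DMAP (0.3 equiv), toluene, reflux, 4 Å MS (removal of MeOH)
Reagents that add atoms: none
Why: DMAP-promoted transesterification of an enolisable beta-keto ester, which runs through an acylketene-type intermediate and is driven by removal of methanol, joins the two fragments without touching their stereocentres.

Step 11
Reactants: 18 (4R)-4,8-dimethylnon-7-en-2-yn-1-yl (1S,5R,6S)-5-methyl-3-oxobicyclo[4.1.0]heptane-2-carboxylate
Product: 19 spiro lactone, (Z)-4'-[(2R)-2,6-dimethylhept-5-en-1-ylidene]-5-methylspiro[bicyclo[4.1.0]heptane-2,3'-oxolane]-2',3-dione (spiro carbon R; alkylidene-bearing lactone carbon anti to the cyclopropane CH2)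
Conditions: In(OTf)3 (10 mol %), DBU (10 mol %), toluene, reflux, anhydrous
Reagents that add atoms: none
Why: Conia-ene cycloisomerisation, in which the trivalent indium enolate adds across the tethered alkyne by 5-exo-dig syn-carbometalation, so protodemetalation leaves the branched substituent cis to the OCH2 group (Z), and the new C-C bond forms on the enolate face away from the neighbouring cyclopropane CH2, which sets the spiro centre.

Step 12
Reactants: 19 spiro lactone
Product: 20 cyclooctanone-fused butenolide (eight-membered ring ketone fused to the butenolide C=C and to the cis cyclopropane; ring CH next to the ketone is S and carries the (2R)-6-methylhept-5-en-2-yl chain)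
Conditions: hν (medium-pressure Hg lamp, Pyrex filter, λ > 300 nm), degassed MeCN (ca. 2 mM), 15-20 °C, no sensitiser; recovered 19 resubmitted
Reagents that add atoms: none
Why: Proposed new method: n-pi* excitation of the ring ketone cleaves the C(=O)-C(spiro) bond (stepwise alpha-cleavage or a concerted suprafacial 1,3-shift) to an acyl radical held beside a tertiary radical delocalised over the lactone carbonyl and the alkylidene, and recombination at the alkylidene CH gives 20. The closest known reaction type is the singlet photochemical 1,3-acyl shift of beta,gamma-unsaturated ketones, which already enlarges 2-alkenylcycloalkanones by two carbons; its use on a spiro alpha-acyl-beta-alkylidene-gamma-butyrolactone is what is new. The eight-membered ring is not closed end to end but arises by insertion of the two alkylidene carbons into the six-membered ring through a four-centre array, the spiro atom holding the breaking bond parallel to the alkene p orbitals, while the lactone ring persists and its C=C becomes endocyclic and tetrasubstituted. The one new stereocentre, the ring CH bearing the side chain, is fixed as S because the acyl carbon stays on the lactone face it occupies in 19 and meets the terminus of the Z-alkylidene, whose branched substituent points towards the OCH2 group. The step needs the 1,3-shift to win over oxa-di-pi-methane rearrangement, decarbonylation and cyclopropylcarbinyl opening, which is served by direct unsensitised long-wavelength irradiation of a dilute degassed solution, by fast in-cage recombination and by the strong stabilisation of the carbon radical. Gain of butenolide conjugation and release of the crowded quaternary centre should bias the photostationary mixture towards 20.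

Step 13
Reactants: 20 cyclooctanone-fused butenolide
Product: 21 cis alcohol (carbinol carbon R; OH cis to the side chain on the neighbouring ring carbon)
Conditions: LiAlH(Ot-Bu)3, THF, -78 °C to -20 °C; aqueous Rochelle salt work-up
Reagents that add atoms: none
Why: Diastereoselective ketone reduction, in which the bulky but weakly basic alkoxyaluminium hydride spares the lactone, avoids enolising the acidic CH between ketone and butenolide, and attacks the carbonyl from the peripheral face opposite the branched side chain, placing the new OH cis to that chain.

Step 14
Reactants: 21 cis alcohol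
Product: 22 acetate with intact prenyl-type side chain
Conditions: Ac2O, pyridine, DMAP (cat.), CH2Cl2, 0 °C to rt
Reagents that add atoms: acetic anhydride, CC(=O)OC(C)=O
Why: DMAP-catalysed acylation of the secondary alcohol proceeds with retention at carbon, and the neighbouring CH is no longer alpha to a ketone and so is not endangered by the amine base.

Step 15
Reactants: 22 acetate with intact prenyl-type side chain
Product: 23 target CNP0205234.1
Conditions: O2, tetraphenylporphyrin (cat.), visible light, CH2Cl2, 0 °C; no reductive work-up; chromatographic separation
Reagents that add atoms: dioxygen, O=O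
Why: Schenck ene reaction, in which singlet oxygen attacks only the electron-rich trisubstituted alkene (the tetrasubstituted butenolide C=C is electron-poor and inert), and abstraction of an allylic CH2 hydrogen with C-O bonding at the dimethyl-substituted carbon gives the tertiary hydroperoxide with the E alkene, the isopropenyl secondary hydroperoxide regioisomer being removed by chromatography.

## Compound list

1 | propanal | CCC=O | starting material
2 | methyl vinyl ketone | CC(=O)C=C | starting material
3 | (R)-2-methyl-5-oxohexanal | O=C[C@H](C)CCC(C)=O | intermediate
4 | (4R)-3-hydroxy-4-methylcyclohexan-1-one (aldol adduct, carbinol epimers, not isolated) | O=C1CC[C@@H](C)C(O)C1 | intermediate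
5 | (R)-4-methylcyclohex-2-en-1-one | C1C[C@@H](C)C=CC1=O | intermediate
6 | (1S,5R,6S)-5-methylbicyclo[4.1.0]heptan-2-one (cyclopropane CH2 trans to methyl) | C1C[C@@H](C)[C@@H]2C[C@@H]2C1=O | intermediate
7 | lithium enolate of 6 (not isolated) | [Li]OC1=CC[C@@H](C)[C@@H]2C[C@@H]21 | intermediate
8 | (1S,5R,6S)-5-methylbicyclo[4.1.0]hept-2-en-2-yl trifluoromethanesulfonate | FC(F)(F)S(=O)(=O)OC1=CC[C@@H](C)[C@@H]2C[C@@H]21 | intermediate
9 | methyl (1S,5R,6S)-5-methylbicyclo[4.1.0]hept-2-ene-2-carboxylate | COC(=O)C1=CC[C@@H](C)[C@@H]2C[C@@H]21 | intermediate
10 | methyl (1S,5R,6S)-5-methyl-3-(pinacolatoboryl)bicyclo[4.1.0]heptane-2-carboxylate (mixture at C2 and C3, not isolated) | COC(=O)C1C(B3OC(C)(C)C(C)(C)O3)C[C@@H](C)[C@@H]2C[C@@H]21 | intermediate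
11 | methyl (1S,5R,6S)-3-hydroxy-5-methylbicyclo[4.1.0]heptane-2-carboxylate (mixture at C2 and C3) | COC(=O)C1C(O)C[C@@H](C)[C@@H]2C[C@@H]21 | intermediate
12 | methyl (1S,5R,6S)-5-methyl-3-oxobicyclo[4.1.0]heptane-2-carboxylate (C2 equilibrating) | COC(=O)C1C(=O)C[C@@H](C)[C@@H]2C[C@@H]21 | intermediate
13 | (R)-citronellal | O=CC[C@H](C)CCC=C(C)C | starting material
14 | (3R)-3,7-dimethylocta-1,6-dien-1-yl nonafluorobutane-1-sulfonate (E/Z mixture) | FC(F)(F)C(F)(F)C(F)(F)C(F)(F)S(=O)(=O)OC=C[C@H](C)CCC=C(C)C | intermediate
15 | formaldehyde (as paraformaldehyde) | C=O | starting material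
16 | lithium (3R)-3,7-dimethyloct-6-en-1-ynide (not isolated) | [Li]C#C[C@H](C)CCC=C(C)C | intermediate
17 | (4R)-4,8-dimethylnon-7-en-2-yn-1-ol | OCC#C[C@H](C)CCC=C(C)C | intermediate
18 | (4R)-4,8-dimethylnon-7-en-2-yn-1-yl (1S,5R,6S)-5-methyl-3-oxobicyclo[4.1.0]heptane-2-carboxylate | O=C1C[C@@H](C)[C@@H]2C[C@@H]2C1C(=O)OCC#C[C@H](C)CCC=C(C)C | intermediate
19 | spiro alpha-acyl-beta-(Z)-alkylidene-gamma-butyrolactone (spiro carbon R) | O=C1C[C@@H](C)[C@@H]2C[C@@H]2[C@]13C(=O)OC/C3=C\[C@H](C)CCC=C(C)C | intermediate
20 | cyclooctanone-fused butenolide (side-chain-bearing ring CH S) | O=C1C[C@@H](C)[C@@H]2C[C@@H]2C2=C(COC2=O)[C@@H]1[C@H](C)CCC=C(C)C | intermediate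
21 | cis alcohol (carbinol carbon R) | O[C@@H]1C[C@@H](C)[C@@H]2C[C@@H]2C2=C(COC2=O)[C@@H]1[C@H](C)CCC=C(C)C | intermediate
22 | acetate with intact prenyl-type side chain | CC(=O)O[C@@H]1C[C@@H](C)[C@@H]2C[C@@H]2C2=C(COC2=O)[C@@H]1[C@H](C)CCC=C(C)C | intermediate
23 | CNP0205234.1 (acetoxy carbon R, ring CHMe R, both cyclopropane CH S, side-chain-bearing ring CH S, side-chain CHMe R, E alkene, tertiary hydroperoxide) | CC(=O)O[C@@H]1C[C@@H](C)[C@@H]2C[C@@H]2C2=C(COC2=O)[C@@H]1[C@H](C)C/C=C/C(C)(C)OO | target

## Step count and risks

Total step count: 15. Longest linear sequence: 13 steps (steps 1-7 and 10-15). The citronellal branch (steps 8-9) joins at step 10.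

**Step 12 (photochemical 1,3-acyl shift).**
- What may go wrong: an unfavourable photostationary state; loss of the stereochemical relay if the radical pair relaxes before recombining; decarbonylation; opening of the cyclopropane next to the radical centre.
- Fallback: it sets out from 18 and comes back at 20. Both the photochemistry and the isolation of 19 are replaced by the thermal, metal-catalysed insertion of an alkyne into the ketone-to-alpha-carbon bond of a cyclic beta-keto ester. This is a known two-carbon enlargement of 2-oxocyclohexanecarboxylates to eight-membered rings. It has been established with terminal alkynes, and here the tether has to make up for the internal alkyne.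
- With [ReBr(CO)3(thf)]2 (cat.) and benzyl isocyanide (cat.) in toluene at 80 °C, the enolate should add across the tethered alkyne. The alkenyl-metal carbon should then close onto the ketone, and retro-aldol cleavage should open the strained ring to the same C(=O)-CH-C=C(C=O)O array.
- The side-chain-bearing CH would then be set by protonation of the extended enolate. Because it is acidic, it could be equilibrated with a catalytic amine base and the epimers separated. No compound outside the list is isolated on this way (F0).

**Step 11 (Conia-ene closure).**
- What may go wrong: slow closure, because the ester must rotate out of its preferred conformation; competing 6-endo or O-cyclisation; acid damage to the trisubstituted alkene; erosion of the alkene geometry.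
- Fallback: it sets out from 17 (and 12) and comes back at 19. The alkene geometry is built before the ring is closed, and the C-C bond is made by cross-coupling instead of cycloisomerisation.
- Syn-hydrostannation of 17 (Bu3SnH, PdCl2(PPh3)2 cat., THF) should place tin on the carbon next to the CH2OH group, away from the branched carbon. This gives (2E,4R)-4,8-dimethyl-2-(tributylstannyl)nona-2,7-dien-1-ol F1.
- Iododestannylation (I2, CH2Cl2, 0 °C) with retention gives (2E,4R)-2-iodo-4,8-dimethylnona-2,7-dien-1-ol F2.
- Transesterification with 12 (DMAP, toluene, reflux) gives the iodoallyl beta-keto ester F3.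
- Copper-catalysed intramolecular C-vinylation of the beta-keto ester enolate (CuI cat., N,N'-dimethylethylenediamine, Cs2CO3, dioxane, heat) closes the five-membered lactone. The alkene geometry is retained, and closure again occurs on the face away from the cyclopropane CH2, giving 19.

**Step 13 (ketone reduction).**
- What may go wrong: poor or reversed facial selectivity in the flexible eight-membered ring; enolisation with epimerisation of the neighbouring CH.
- Fallback: it sets out from 20 and comes back at 22. The carbinol configuration is fixed by SN2 inversion instead of by face selection.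
- The ketone is reduced under non-basic conditions that favour the other face (NaBH4, CeCl3·7H2O, MeOH, -78 °C) to the trans alcohol F4.
- A Mitsunobu reaction with acetic acid (PPh3, DIAD, toluene, 0 °C to rt) then installs the acetate with inversion and gives 22 directly.

## Further compounds

F0 | step 12 | none | none
F1 | step 11 | (2E,4R)-4,8-dimethyl-2-(tributylstannyl)nona-2,7-dien-1-ol | OC/C([Sn](CCCC)(CCCC)CCCC)=C\[C@H](C)CCC=C(C)C
F2 | step 11 | (2E,4R)-2-iodo-4,8-dimethylnona-2,7-dien-1-ol | OC/C(I)=C\[C@H](C)CCC=C(C)C
F3 | step 11 | (2E,4R)-2-iodo-4,8-dimethylnona-2,7-dien-1-yl (1S,5R,6S)-5-methyl-3-oxobicyclo[4.1.0]heptane-2-carboxylate | O=C1C[C@@H](C)[C@@H]2C[C@@H]2C1C(=O)OC/C(I)=C\[C@H](C)CCC=C(C)C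
F4 | step 13 | trans alcohol (carbinol epimer of 21) | O[C@H]1C[C@@H](C)[C@@H]2C[C@@H]2C2=C(COC2=O)[C@@H]1[C@H](C)CCC=C(C)C
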